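The route rests on disconnecting the ring C–O bond of the diaryl ether that joins rings C and D. In the target, the ring C carbon bearing the free OH is ortho to the carbon bearing this ether oxygen. A formyl group placed on the OH carbon therefore activates the adjacent C–F bond for SNAr and is afterwards converted into that OH by Dakin oxidation. The key step closes the 19-membered ring and forms the C–O bond in one operation. Its open-chain precursor already contains the A–O–B ether and both CH2CH2 bridges, and carries one free phenol on ring D and a 3-fluoro-4-formylphenyl ring C.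

Key step: step 7

Remark: ring A is the methoxy-bearing ring, ring B the 1,4-linked ring, ring C the ring that carries OH in the target (CHO and F earlier), ring D the 1,3-linked ring. The alkene made in step 5 is expected as an E/Z mixture and is drawn without geometry, because hydrogenation in step 6 erases it.

Step 1
Reactants: 1 isovanillin (3-hydroxy-4-methoxybenzaldehyde); 2 4-vinylphenylboronic acid
Product: 3 4-methoxy-3-(4-vinylphenoxy)benzaldehyde
Conditions: 2 (2 equiv), Cu(OAc)2 (2 equiv), pyridine (5 equiv), 4 Å MS, CH2Cl2, air, rt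
Reagents that add atoms: none
Why: Chan–Lam oxidative O-arylation: the aryl group of the boronic acid is transferred to copper and reductive elimination from the copper phenoxide forms the diaryl ether at room temperature, conditions under which the aldehyde and the vinyl group are spectators.

Step 2
Reactants: 4 4-bromo-2-fluorobenzaldehyde
Product: 5 2-(4-bromo-2-fluorophenyl)-1,3-dioxolane
Conditions: HOCH2CH2OH (3 equiv), p-TsOH·H2O (cat.), toluene, reflux (Dean–Stark)
Reagents that add atoms: ethylene glycol, OCCO
Why: Acid-catalysed acetalisation with azeotropic removal of water converts the aldehyde into a dioxolane that withstands the later ylide and hydrogenation conditions and keeps the C–F bond unactivated until the aldehyde is released.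

Step 3
Reactants: 3 4-methoxy-3-(4-vinylphenoxy)benzaldehyde; 5 2-(4-bromo-2-fluorophenyl)-1,3-dioxolane
Product: 6 3-(4-{(E)-2-[4-(1,3-dioxolan-2-yl)-3-fluorophenyl]ethenyl}phenoxy)-4-methoxybenzaldehyde
Conditions: Pd(OAc)2 (5 mol %), P(o-tol)3 (10 mol %), Et3N, DMF, 100 °C
Reagents that add atoms: none
Why: Mizoroki–Heck coupling: oxidative addition of the only C–Br bond, syn insertion of the only alkene and syn β-hydride elimination should give the E-stilbene, with the C–F bond, the acetal and the aldehyde untouched.

Step 4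
Reactants: 7 3-benzyloxybenzyl alcohol
Product: 9 (3-benzyloxybenzyl)triphenylphosphonium bromide, via 3-benzyloxybenzyl bromide 8 (not isolated)
Conditions: PPh3·HBr, MeCN, reflux
Reagents that add atoms: triphenylphosphine hydrobromide, [Br-].[PH+](c1ccccc1)(c1ccccc1)c1ccccc1
Why: Direct phosphonium salt formation from a benzylic alcohol: HBr released from the salt converts the alcohol into the benzylic bromide, which triphenylphosphine alkylates (SN2), while the aryl benzyl ether is stable to this weakly acidic medium.

Step 5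
Reactants: 6 3-(4-{(E)-2-[4-(1,3-dioxolan-2-yl)-3-fluorophenyl]ethenyl}phenoxy)-4-methoxybenzaldehyde; 9 (3-benzyloxybenzyl)triphenylphosphonium bromide
Product: 11 2-[4-((E)-2-{4-[5-(2-(3-benzyloxyphenyl)ethenyl)-2-methoxyphenoxy]phenyl}ethenyl)-2-fluorophenyl]-1,3-dioxolane (ring A–ring D alkene as E/Z mixture), via phosphorus ylide 10 (not isolated)
Conditions: 9, KOtBu, THF, 0 °C; then 6, 0 °C → rt
Reagents that add atoms: none
Why: Wittig olefination of the single free aldehyde by the semi-stabilised benzylic ylide; the E/Z ratio is irrelevant because the double bond is saturated in the next step, and the acetal and the unactivated C–F bond tolerate the base.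

Step 6
Reactants: 11 2-[4-((E)-2-{4-[5-(2-(3-benzyloxyphenyl)ethenyl)-2-methoxyphenoxy]phenyl}ethenyl)-2-fluorophenyl]-1,3-dioxolane
Product: 13 2-fluoro-4-[2-(4-{5-[2-(3-hydroxyphenyl)ethyl]-2-methoxyphenoxy}phenyl)ethyl]benzaldehyde, via acetal phenol 12 (not isolated)
Conditions: H2 (1 atm), 10% Pd/C, NaHCO3, EtOAc–EtOH, rt; filter; then 2 M HCl, THF, rt
Reagents that add atoms: water, O
Why: Catalytic hydrogenation saturates both stilbene double bonds and hydrogenolyses the aryl benzyl ether while the bicarbonate-buffered medium keeps the dioxolane closed (so no free aldehyde meets the catalyst), and subsequent acid-catalysed acetal hydrolysis releases the formyl group.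

Step 7
Reactants: 13 2-fluoro-4-[2-(4-{5-[2-(3-hydroxyphenyl)ethyl]-2-methoxyphenoxy}phenyl)ethyl]benzaldehyde
Product: 14 macrocyclic aldehyde: the 19-membered cycle ring A–O–ring B–CH2CH2–ring C–O–ring D–CH2CH2–ring A, in which ring C carries CHO ortho to the new ether oxygen and para to its CH2CH2 arm, and ring A keeps OMe ortho to the ring B ether oxygen
Conditions: Cs2CO3 (3 equiv), 4 Å MS, dry degassed DMSO, 100 °C, Ar; 13 added by syringe pump over 12 h (final 2 mM)
Reagents that add atoms: none
Why: Carbonate deprotonates the ring D phenol and the phenoxide adds to the fluorine-bearing carbon of ring C, the charge of the resulting Meisenheimer anion being delocalised onto the ortho formyl oxygen before fluoride is expelled (addition–elimination SNAr). The closest known reaction type is carbonate-mediated diaryl ether formation from phenols and 2-fluorobenzaldehydes, together with SNAr macroetherification of activated fluoroarenes. The 19-membered ring closes end to end by ipso attack of oxygen on an aromatic carbon, the new ring C carbon–oxygen bond being the only bond formed. No stereocentre is created. The step needs ring closure to outrun intermolecular substitution, which slow addition into a hot dilute suspension should secure, and it needs site selectivity, which the substrate secures by holding exactly one phenol and exactly one formyl-activated C–F bond.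

Step 8
Reactants: 14 macrocyclic aldehyde
Product: 16 target macrocycle (14 in which the ring C formyl group is replaced by OH), via aryl formate 15 (not isolated)
Conditions: m-CPBA (1.3 equiv), CH2Cl2, 0 °C → rt; aq Na2S2O3/NaHCO3 wash; then K2CO3 (cat.), MeOH, rt
Reagents that add atoms: m-CPBA, OOC(=O)c1cccc(Cl)c1
Why: Dakin-type Baeyer–Villiger oxidation: the peracid adds to the formyl group and the ring C carbon, made migration-prone by the ortho aryloxy and para alkyl donors, shifts to oxygen to give the aryl formate, which carbonate-catalysed methanolysis cleaves to the phenol without touching the ring A methyl ether.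

Compound list
1 | isovanillin (3-hydroxy-4-methoxybenzaldehyde) | COc1ccc(C=O)cc1O | starting material
2 | 4-vinylphenylboronic acid | C=Cc1ccc(cc1)B(O)O | starting material
3 | 4-methoxy-3-(4-vinylphenoxy)benzaldehyde | COc1ccc(C=O)cc1Oc1ccc(C=C)cc1 | intermediate
4 | 4-bromo-2-fluorobenzaldehyde | O=Cc1ccc(Br)cc1F | starting material
5 | 2-(4-bromo-2-fluorophenyl)-1,3-dioxolane | Fc1cc(Br)ccc1C1OCCO1 | intermediate
6 | 3-(4-{(E)-2-[4-(1,3-dioxolan-2-yl)-3-fluorophenyl]ethenyl}phenoxy)-4-methoxybenzaldehyde | COc1ccc(C=O)cc1Oc1ccc(/C=C/c2ccc(C3OCCO3)c(F)c2)cc1 | intermediate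
7 | 3-benzyloxybenzyl alcohol | OCc1cccc(OCc2ccccc2)c1 | starting material
8 | 3-benzyloxybenzyl bromide (not isolated) | BrCc1cccc(OCc2ccccc2)c1 | intermediate
9 | (3-benzyloxybenzyl)triphenylphosphonium bromide | [Br-].c1ccc(cc1)COc1cccc(C[P+](c2ccccc2)(c2ccccc2)c2ccccc2)c1 | intermediate
10 | (3-benzyloxybenzylidene)triphenylphosphorane, the phosphorus ylide (not isolated) | c1ccc(cc1)COc1cccc(C=P(c2ccccc2)(c2ccccc2)c2ccccc2)c1 | intermediate
11 | 2-[4-((E)-2-{4-[5-(2-(3-benzyloxyphenyl)ethenyl)-2-methoxyphenoxy]phenyl}ethenyl)-2-fluorophenyl]-1,3-dioxolane, ring A–ring D alkene E/Z | COc1ccc(C=Cc2cccc(OCc3ccccc3)c2)cc1Oc1ccc(/C=C/c2ccc(C3OCCO3)c(F)c2)cc1 | intermediate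
12 | 3-[2-(3-{4-[2-(4-(1,3-dioxolan-2-yl)-3-fluorophenyl)ethyl]phenoxy}-4-methoxyphenyl)ethyl]phenol, the acetal phenol (not isolated) | COc1ccc(CCc2cccc(O)c2)cc1Oc1ccc(CCc2ccc(C3OCCO3)c(F)c2)cc1 | intermediate
13 | 2-fluoro-4-[2-(4-{5-[2-(3-hydroxyphenyl)ethyl]-2-methoxyphenoxy}phenyl)ethyl]benzaldehyde, the open-chain cyclisation precursor | COc1ccc(CCc2cccc(O)c2)cc1Oc1ccc(CCc2ccc(C=O)c(F)c2)cc1 | intermediate
14 | macrocyclic aldehyde (19-membered A–O–B–CH2CH2–C–O–D–CH2CH2 cycle, CHO on ring C ortho to the ring D ether oxygen) | COc1ccc2cc1Oc1ccc(cc1)CCc1ccc(C=O)c(c1)Oc1cccc(c1)CC2 | intermediate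
15 | macrocyclic aryl formate (14 with OCHO in place of CHO; not isolated) | COc1ccc2cc1Oc1ccc(cc1)CCc1ccc(OC=O)c(c1)Oc1cccc(c1)CC2 | intermediate
16 | CNP0132125.0 (14 with OH in place of CHO) | COc1ccc2cc1Oc1ccc(cc1)CCc1ccc(O)c(c1)Oc1cccc(c1)CC2 | target

Total step count: 8. Longest linear sequence: 6 steps (1, 3, 5, 6, 7, 8 from isovanillin; equally 2, 3, 5, 6, 7, 8 from 4-bromo-2-fluorobenzaldehyde).

Steps most likely to fail

Step 7. Ring closure may lose to intermolecular substitution, giving oligomers. The substitution may also stall, since a formyl group is only a moderate activator, while the base slowly degrades the aldehyde. DMSO is chosen over an amide solvent so that no amine nucleophile builds up during the long, dilute reaction. The fallback sets out from 3 and 9 and rejoins the route at 16; it exchanges the formyl activator for a nitro group, which is known to permit such closures near room temperature. Wittig reaction of 3 with ylide 10 (from 9, KOtBu, THF) should give 1-[2-(3-benzyloxyphenyl)ethenyl]-4-methoxy-3-(4-vinylphenoxy)benzene F1. Heck coupling of its terminal vinyl group with commercial 4-bromo-2-fluoro-1-nitrobenzene (Pd(OAc)2, Bu4NBr, NaHCO3, DMF, 80 °C) should give 1-[2-(3-benzyloxyphenyl)ethenyl]-3-{4-[(E)-2-(3-fluoro-4-nitrophenyl)ethenyl]phenoxy}-4-methoxybenzene F2. Homogeneous hydrogenation (H2, RhCl(PPh3)3, toluene–EtOH, 50 °C) should saturate both alkenes while sparing the nitro group and benzyl ether, giving 1-[2-(3-benzyloxyphenyl)ethyl]-3-{4-[2-(3-fluoro-4-nitrophenyl)ethyl]phenoxy}-4-methoxybenzene F3. Debenzylation with BCl3 and pentamethylbenzene (CH2Cl2, −78 °C) should give 3-[2-(3-{4-[2-(3-fluoro-4-nitrophenyl)ethyl]phenoxy}-4-methoxyphenyl)ethyl]phenol F4. Nitro-activated SNAr closure (K2CO3, DMF, high dilution, rt to 40 °C) should give the macrocyclic nitroarene F5. Reduction (H2, Pd/C, EtOAc) should give the macrocyclic aniline F6. Diazotisation (NaNO2, aq H2SO4, 0 °C) should give the diazonium hydrogensulfate F7, which is hydrolysed without isolation (Cu(NO3)2, Cu2O, water, rt) to 16.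

Step 6. Hydrogenolysis of the benzylic acetal followed by over-reduction of the liberated aldehyde, or sluggish cleavage of the benzyl ether, may erode the yield. The fallback sets out from 11 and returns at 13, separating the three events and using no metal catalyst. Diimide reduction of 11 (TsNHNH2, NaOAc, DME–water, reflux) should give the saturated benzyl ether acetal 2-{4-[2-(4-{5-[2-(3-benzyloxyphenyl)ethyl]-2-methoxyphenoxy}phenyl)ethyl]-2-fluorophenyl}-1,3-dioxolane F8. Acetal hydrolysis (2 M HCl, THF, rt) should give 4-[2-(4-{5-[2-(3-benzyloxyphenyl)ethyl]-2-methoxyphenoxy}phenyl)ethyl]-2-fluorobenzaldehyde F9. Lewis-acid debenzylation (BCl3, pentamethylbenzene, CH2Cl2, −78 °C), which spares aryl methyl ethers and aldehydes at that temperature, should give 13.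

Step 1. Protodeboronation and oxidative homocoupling of the boronic acid, slow arylation of the ortho-substituted phenol, or polymerisation of the vinyl group may limit conversion. The fallback sets out from 1 and returns at 3, building the ether from an aryl halide and installing the vinyl group afterwards. Ullmann coupling of 1 with 1-bromo-4-iodobenzene at the iodide (CuI, N,N-dimethylglycine hydrochloride, Cs2CO3, dioxane, 90 °C) should give 3-(4-bromophenoxy)-4-methoxybenzaldehyde F10. Suzuki–Miyaura vinylation with potassium vinyltrifluoroborate (PdCl2(dppf), Cs2CO3, THF–water, 80 °C) should give 3.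

Further compounds
F1 | step 7 | 1-[2-(3-benzyloxyphenyl)ethenyl]-4-methoxy-3-(4-vinylphenoxy)benzene (E/Z) | COc1ccc(C=Cc2cccc(OCc3ccccc3)c2)cc1Oc1ccc(C=C)cc1
F2 | step 7 | 1-[2-(3-benzyloxyphenyl)ethenyl]-3-{4-[(E)-2-(3-fluoro-4-nitrophenyl)ethenyl]phenoxy}-4-methoxybenzene | COc1ccc(C=Cc2cccc(OCc3ccccc3)c2)cc1Oc1ccc(/C=C/c2ccc([N+](=O)[O-])c(F)c2)cc1
F3 | step 7 | 1-[2-(3-benzyloxyphenyl)ethyl]-3-{4-[2-(3-fluoro-4-nitrophenyl)ethyl]phenoxy}-4-methoxybenzene | COc1ccc(CCc2cccc(OCc3ccccc3)c2)cc1Oc1ccc(CCc2ccc([N+](=O)[O-])c(F)c2)cc1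
F4 | step 7 | 3-[2-(3-{4-[2-(3-fluoro-4-nitrophenyl)ethyl]phenoxy}-4-methoxyphenyl)ethyl]phenol | COc1ccc(CCc2cccc(O)c2)cc1Oc1ccc(CCc2ccc([N+](=O)[O-])c(F)c2)cc1
F5 | step 7 | macrocyclic nitroarene (14 with NO2 in place of CHO) | COc1ccc2cc1Oc1ccc(cc1)CCc1ccc([N+](=O)[O-])c(c1)Oc1cccc(c1)CC2
F6 | step 7 | macrocyclic aniline (14 with NH2 in place of CHO) | COc1ccc2cc1Oc1ccc(cc1)CCc1ccc(N)c(c1)Oc1cccc(c1)CC2
F7 | step 7 | macrocyclic arenediazonium hydrogensulfate (not isolated) | COc1ccc2cc1Oc1ccc(cc1)CCc1ccc([N+]#N)c(c1)Oc1cccc(c1)CC2.OS(=O)(=O)[O-]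
F8 | step 6 | 2-{4-[2-(4-{5-[2-(3-benzyloxyphenyl)ethyl]-2-methoxyphenoxy}phenyl)ethyl]-2-fluorophenyl}-1,3-dioxolane | COc1ccc(CCc2cccc(OCc3ccccc3)c2)cc1Oc1ccc(CCc2ccc(C3OCCO3)c(F)c2)cc1
F9 | step 6 | 4-[2-(4-{5-[2-(3-benzyloxyphenyl)ethyl]-2-methoxyphenoxy}phenyl)ethyl]-2-fluorobenzaldehyde | COc1ccc(CCc2cccc(OCc3ccccc3)c2)cc1Oc1ccc(CCc2ccc(C=O)c(F)c2)cc1
F10 | step 1 | 3-(4-bromophenoxy)-4-methoxybenzaldehyde | COc1ccc(C=O)cc1Oc1ccc(Br)cc1
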